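**Retrosynthetic overview**

1. The target is (2S)-5,7-dihydroxy-4'-methoxy-6-prenylflavanone; the last step only removes two MOM ethers from O5 and O7.
2. Key disconnection: ring C is cut at both of its bonds to ring A (O1–C8a and C4–C4a), giving a 3,5-bis(MOM-oxy)-4-prenylbenzyne and the alkoxide of methyl (S)-3-hydroxy-3-(4-methoxyphenyl)propanoate, stored as its TMS ether.
3. Enabling feature: C8a and C4a are adjacent ring-A carbons carrying the ether oxygen O1 and the acyl carbon C4 (an aryne retron). The oxygen at C5 next to C4a steers the alkoxide to C8a and the aryl anion to C4a, and the prenyl group at C6 lies para to C8a on the symmetry axis of the phloroglucinol core.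
4. Aryne precursor: resorcinol, bis-MOM ether, prenylation between the ethers, C–H borylation/oxidation para to the prenyl group, carbamate-directed ortho-silylation, triflate.
5. Rings A and B are bought; ring C is the only ring formed (step 9). C2 is set by asymmetric transfer hydrogenation of the commercial β-keto ester and carried through unchanged.

Key step: step 9

Remark: flavanone numbering (O1, C2, C3, C4, C4a, C5 to C8, C8a) is used for the target and its precursors; the TMS ether 17 is assumed to be used directly after a non-aqueous work-up.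

**Step 1**
Reactants: 1 resorcinol
Product: 2 1,3-bis(methoxymethoxy)benzene
Conditions: MOMCl (2.4 equiv), i-Pr2NEt (3 equiv), CH2Cl2, 0 °C to rt
Reagents that add atoms: chloromethyl methyl ether (MOMCl), COCCl
Why: Standard MOM protection in which each phenol is O-alkylated by the reactive α-chloro ether in the presence of the amine base (Williamson-type etherification), giving acetals that survive organolithiums and fluoride.

**Step 2**
Reactants: 2 1,3-bis(methoxymethoxy)benzene; 3 prenyl bromide (1-bromo-3-methylbut-2-ene)
Product: 5 1,3-bis(methoxymethoxy)-2-(3-methylbut-2-en-1-yl)benzene, via aryllithium 4 (not isolated)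
Conditions: n-BuLi (1.1 equiv), THF, 0 °C to rt; then CuI (10 mol %), 3, −78 °C to rt
Reagents that add atoms: n-butyllithium, [Li]CCCC (its lithium stays only in intermediate 4)
Why: Directed ortho-metalation in which both MOM ethers direct n-BuLi to the carbon between them, followed by CuI-catalysed SN2 allylation of the aryllithium at the primary carbon of prenyl bromide, a known prenylation of MOM-protected resorcinols.

**Step 3**
Reactants: 5 1,3-bis(methoxymethoxy)-2-(3-methylbut-2-en-1-yl)benzene
Product: 7 3,5-bis(methoxymethoxy)-4-(3-methylbut-2-en-1-yl)phenol, via arylboronate 6 (not isolated)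
Conditions: [Ir(OMe)(cod)]2 (1.5 mol %), 4,4'-di-tert-butyl-2,2'-bipyridine (3 mol %), B2pin2 (1.0 equiv), THF, 80 °C; then aq NaOH, 30% H2O2, 0 °C to rt; neutralise to pH 6
Reagents that add atoms: bis(pinacolato)diboron, CC1(C)OB(OC1(C)C)B1OC(C)(C)C(C)(C)O1 (its boron stays only in intermediate 6); hydrogen peroxide, OO (the phenol oxygen)
Why: Iridium-catalysed C–H borylation is sterically controlled, the only ring C–H without an ortho substituent is the one para to the prenyl group, the trisubstituted alkene is expected to stay inert to the boryl catalyst, and alkaline H2O2 turns the C–B bond into C–O at the same carbon (one-pot borylation/oxidation to a phenol).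

**Step 4**
Reactants: 7 3,5-bis(methoxymethoxy)-4-(3-methylbut-2-en-1-yl)phenol
Product: 8 3,5-bis(methoxymethoxy)-4-(3-methylbut-2-en-1-yl)phenyl N-(propan-2-yl)carbamate
Conditions: i-PrNCO (1.5 equiv), Et3N (0.2 equiv), CH2Cl2, rt
Reagents that add atoms: isopropyl isocyanate, CC(C)N=C=O
Why: Amine-catalysed addition of the phenol to the isocyanate gives the N-isopropyl carbamate, a strong ortho-directing group that can later be removed under mild amine conditions.

**Step 5**
Reactants: 8 3,5-bis(methoxymethoxy)-4-(3-methylbut-2-en-1-yl)phenyl N-(propan-2-yl)carbamate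
Product: 12 3,5-bis(methoxymethoxy)-4-(3-methylbut-2-en-1-yl)-2-(trimethylsilyl)phenyl N-(propan-2-yl)carbamate, via N-silyl carbamate 9 (not isolated), via aryllithium 10 (not isolated), via disilyl carbamate 11 (not isolated)
Conditions: TBSOTf (1.1 equiv), TMEDA (1.1 equiv), Et2O, 0 °C to rt; then TMEDA (2 equiv), n-BuLi (2 equiv), −78 °C; TMSCl, −78 °C to rt; cold aq NaHSO4 (brief)
Reagents that add atoms: chlorotrimethylsilane, C[Si](C)(C)Cl; tert-butyldimethylsilyl triflate, CC(C)(C)[Si](C)(C)OS(=O)(=O)C(F)(F)F (its silyl group stays only in intermediates 9 to 11); n-butyllithium, [Li]CCCC (its lithium stays only in intermediate 10)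
Why: After in situ N-silylation the carbamate acts as a tertiary O-aryl carbamate, which together with the neighbouring MOM ether directs lithiation to the ring carbon between them (directed ortho-metalation, the two such carbons being equivalent by symmetry), and TMSCl traps the aryllithium before the N-silyl group is hydrolysed on work-up.

**Step 6**
Reactants: 12 3,5-bis(methoxymethoxy)-4-(3-methylbut-2-en-1-yl)-2-(trimethylsilyl)phenyl N-(propan-2-yl)carbamate
Product: 14 3,5-bis(methoxymethoxy)-4-(3-methylbut-2-en-1-yl)-2-(trimethylsilyl)phenyl trifluoromethanesulfonate, via silylphenol 13 (not isolated)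
Conditions: Et2NH (1.5 equiv), DBU (1.5 equiv), MeCN, 40 °C; then PhNTf2 (1.5 equiv), rt
Reagents that add atoms: N-phenylbis(trifluoromethanesulfonimide), O=S(=O)(N(c1ccccc1)S(=O)(=O)C(F)(F)F)C(F)(F)F
Why: DBU deprotonates the carbamate N–H so that isopropyl isocyanate is eliminated (E1cB) and scavenged by Et2NH as a urea, and the phenoxide is triflated in the same flask by PhNTf2 to give the ortho-silylaryl triflate, the standard fluoride-triggered aryne precursor.

**Step 7**
Reactants: 15 methyl 3-(4-methoxyphenyl)-3-oxopropanoate
Product: 16 methyl (3S)-3-hydroxy-3-(4-methoxyphenyl)propanoate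
Conditions: RuCl[(S,S)-TsDPEN](p-cymene) (1 mol %), HCO2H/Et3N (5:2), 30 °C
Reagents that add atoms: none
Why: Noyori asymmetric transfer hydrogenation in which the (S,S)-TsDPEN ruthenium hydride delivers hydride to the Re face of the aryl ketone in the same sense as for acetophenone, which sets the only stereocentre of the target as (S) and leaves the ester untouched.

**Step 8**
Reactants: 16 methyl (3S)-3-hydroxy-3-(4-methoxyphenyl)propanoate
Product: 17 methyl (3S)-3-(4-methoxyphenyl)-3-[(trimethylsilyl)oxy]propanoate
Conditions: TMSCl (1.2 equiv), imidazole (1.5 equiv), CH2Cl2, 0 °C; filtration through basic alumina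
Reagents that add atoms: chlorotrimethylsilane, C[Si](C)(C)Cl
Why: Silylation of the secondary alcohol (TMSCl/imidazole) stores the hydroxyl as a fluoride-labile TMS ether, a latent alkoxide, without touching the stereocentre.

**Step 9**
Reactants: 14 3,5-bis(methoxymethoxy)-4-(3-methylbut-2-en-1-yl)-2-(trimethylsilyl)phenyl trifluoromethanesulfonate; 17 methyl (3S)-3-(4-methoxyphenyl)-3-[(trimethylsilyl)oxy]propanoate
Product: 21 (2S)-5,7-bis(methoxymethoxy)-2-(4-methoxyphenyl)-6-(3-methylbut-2-en-1-yl)-2,3-dihydro-4H-chromen-4-one, via aryne 18 (not isolated), via cesium alkoxide 19 (not isolated), via aryl anion 20 (not isolated)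
Conditions: 14 (1.5 equiv) and 17 (1.0 equiv) added together over 2 h to CsF (4 equiv), 18-crown-6 (1 equiv), THF, 0 °C to rt; then AcOH (1.5 equiv), 0 °C
Reagents that add atoms: cesium fluoride, [Cs+].[F-] (its cesium stays only in intermediates 19 and 20; 21 holds no atom from it)
Why: Proposed new method: fluoride removes the aryl TMS group of 14 so that triflate leaves and aryne 18 forms, while fluoride also cleaves the O–SiMe3 bond of 17 to the proton-free cesium alkoxide 19, which adds to the aryne carbon remote from the C5 OMOM group (the future C8a) to give aryl anion 20 at C4a, and this anion attacks the ester carbonyl and expels methoxide. The closest known reaction type is the CsF-mediated annulation of arynes with salicylate esters to xanthones (phenoxide addition, then intramolecular acyl substitution by the aryl anion), which has not been shown for an aliphatic β-oxido ester or for closing a chromanone ring. Ring C is closed by a 6-exo-trig addition–elimination of the aryl anion at the ester carbon, directly after the intermolecular O–aryl bond formation. No stereocentre is created: C2 is the carbinol carbon of 17, none of its bonds is broken, and the (S) configuration set in step 7 is carried over with the same descriptor. The regioselectivity needed (oxygen at C8a, acyl at C4a) is secured by the OMOM group at C5, which distorts the aryne and stabilises negative charge on the adjacent C4a as in 3-alkoxybenzynes, and acylation is favoured over protonation of 20 because the alkoxide is unveiled from a silyl ether in THF so that no O–H is present. Excess 14 should silylate or arylate the expelled methoxide, which together with the low temperature and the slow joint addition limits retro-aldol cleavage of 19 and base-induced opening of ring C in 21.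

**Step 10**
Reactants: 21 (2S)-5,7-bis(methoxymethoxy)-2-(4-methoxyphenyl)-6-(3-methylbut-2-en-1-yl)-2,3-dihydro-4H-chromen-4-one
Product: 22 (2S)-5,7-dihydroxy-2-(4-methoxyphenyl)-6-(3-methylbut-2-en-1-yl)-2,3-dihydro-4H-chromen-4-one
Conditions: 3 M aq HCl, MeOH, rt to 40 °C, stopped at full conversion
Reagents that add atoms: none
Why: Acid-catalysed methanolysis of the two aryl MOM acetals (acetal exchange to dimethoxymethane) frees the 5- and 7-hydroxyls under conditions known for prenylated flavanones, mild enough that the prenyl alkene should not cyclise onto the flanking phenols and C2 should keep its configuration.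

**Compound list**

1 | resorcinol (benzene-1,3-diol) | Oc1cccc(O)c1 | starting material
2 | 1,3-bis(methoxymethoxy)benzene | COCOc1cccc(OCOC)c1 | intermediate
3 | prenyl bromide (1-bromo-3-methylbut-2-ene) | CC(C)=CCBr | starting material
4 | [2,6-bis(methoxymethoxy)phenyl]lithium (not isolated) | COCOc1cccc(OCOC)c1[Li] | intermediate
5 | 1,3-bis(methoxymethoxy)-2-(3-methylbut-2-en-1-yl)benzene | COCOc1cccc(OCOC)c1CC=C(C)C | intermediate
6 | 2-[3,5-bis(methoxymethoxy)-4-(3-methylbut-2-en-1-yl)phenyl]-4,4,5,5-tetramethyl-1,3,2-dioxaborolane (not isolated) | COCOc1cc(B2OC(C)(C)C(C)(C)O2)cc(OCOC)c1CC=C(C)C | intermediate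
7 | 3,5-bis(methoxymethoxy)-4-(3-methylbut-2-en-1-yl)phenol | COCOc1cc(O)cc(OCOC)c1CC=C(C)C | intermediate
8 | 3,5-bis(methoxymethoxy)-4-(3-methylbut-2-en-1-yl)phenyl N-(propan-2-yl)carbamate | CC(C)NC(=O)Oc1cc(OCOC)c(CC=C(C)C)c(OCOC)c1 | intermediate
9 | 3,5-bis(methoxymethoxy)-4-(3-methylbut-2-en-1-yl)phenyl N-(tert-butyldimethylsilyl)-N-(propan-2-yl)carbamate (not isolated) | CC(C)N([Si](C)(C)C(C)(C)C)C(=O)Oc1cc(OCOC)c(CC=C(C)C)c(OCOC)c1 | intermediate
10 | 2-lithio derivative of 9 (lithium on the ring carbon between the carbamate and a MOM ether; not isolated) | CC(C)N([Si](C)(C)C(C)(C)C)C(=O)Oc1cc(OCOC)c(CC=C(C)C)c(OCOC)c1[Li] | intermediate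
11 | 3,5-bis(methoxymethoxy)-4-(3-methylbut-2-en-1-yl)-2-(trimethylsilyl)phenyl N-(tert-butyldimethylsilyl)-N-(propan-2-yl)carbamate (not isolated) | CC(C)N([Si](C)(C)C(C)(C)C)C(=O)Oc1cc(OCOC)c(CC=C(C)C)c(OCOC)c1[Si](C)(C)C | intermediate
12 | 3,5-bis(methoxymethoxy)-4-(3-methylbut-2-en-1-yl)-2-(trimethylsilyl)phenyl N-(propan-2-yl)carbamate | CC(C)NC(=O)Oc1cc(OCOC)c(CC=C(C)C)c(OCOC)c1[Si](C)(C)C | intermediate
13 | 3,5-bis(methoxymethoxy)-4-(3-methylbut-2-en-1-yl)-2-(trimethylsilyl)phenol (held as its DBU salt, not isolated) | COCOc1cc(O)c([Si](C)(C)C)c(OCOC)c1CC=C(C)C | intermediate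
14 | 3,5-bis(methoxymethoxy)-4-(3-methylbut-2-en-1-yl)-2-(trimethylsilyl)phenyl trifluoromethanesulfonate | COCOc1cc(OS(=O)(=O)C(F)(F)F)c([Si](C)(C)C)c(OCOC)c1CC=C(C)C | intermediate
15 | methyl 3-(4-methoxyphenyl)-3-oxopropanoate | COC(=O)CC(=O)c1ccc(OC)cc1 | starting material
16 | methyl (3S)-3-hydroxy-3-(4-methoxyphenyl)propanoate | COC(=O)C[C@H](O)c1ccc(OC)cc1 | intermediate
17 | methyl (3S)-3-(4-methoxyphenyl)-3-[(trimethylsilyl)oxy]propanoate | COC(=O)C[C@H](O[Si](C)(C)C)c1ccc(OC)cc1 | intermediate
18 | 3,5-bis(methoxymethoxy)-4-(3-methylbut-2-en-1-yl)benzyne (1,2-didehydrobenzene; not isolated) | COCOC1=C(CC=C(C)C)C(OCOC)=CC#C1 | intermediate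
19 | cesium (1S)-3-methoxy-1-(4-methoxyphenyl)-3-oxopropan-1-olate (not isolated) | [Cs+].COC(=O)C[C@H]([O-])c1ccc(OC)cc1 | intermediate
20 | cesium aryl anion from addition of 19 to 18: methyl (3S)-3-aryloxy-3-(4-methoxyphenyl)propanoate with the carbanion ortho to the new ether oxygen and to a MOM ether (not isolated) | [Cs+].COC(=O)C[C@H](Oc1cc(OCOC)c(CC=C(C)C)c(OCOC)[c-]1)c1ccc(OC)cc1 | intermediate
21 | (2S)-5,7-bis(methoxymethoxy)-2-(4-methoxyphenyl)-6-(3-methylbut-2-en-1-yl)-2,3-dihydro-4H-chromen-4-one | COc1ccc([C@@H]2CC(=O)c3c(cc(OCOC)c(CC=C(C)C)c3OCOC)O2)cc1 | intermediate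
22 | (2S)-5,7-dihydroxy-2-(4-methoxyphenyl)-6-(3-methylbut-2-en-1-yl)-2,3-dihydro-4H-chromen-4-one | COc1ccc([C@@H]2CC(=O)c3c(cc(O)c(CC=C(C)C)c3O)O2)cc1 | target

**Step count**

Total step count: 10. Longest linear sequence: 8 steps (resorcinol to the target through steps 1, 2, 3, 4, 5, 6, 9 and 10); steps 7 and 8 prepare the side-chain partner.

**Steps most likely to fail, with fallbacks**

1. Step 9 (Proposed new method). The cesium alkoxide may fragment by retro-aldol cleavage or add too slowly to intercept the aryne, the aryl anion may be protonated before it acylates, and the base set free may open ring C and erode the configuration at C2. The fallback uses known reactions and sets C2 by a catalyst instead; it sets out from 14 and comes back at 21. CsF-mediated C–O insertion of the aryne from 14 into acetic acid (carboxylate addition at the same remote carbon, then acyl shift to the OMOM-flanked carbon; THF, sealed tube, heating) should give the ortho-hydroxyacetophenone 1-[6-hydroxy-2,4-bis(methoxymethoxy)-3-(3-methylbut-2-en-1-yl)phenyl]ethan-1-one F1. Condensation with N,N-dimethylformamide dimethyl acetal in warm toluene should give the enaminone F2, which should close in warm acetic acid with loss of dimethylamine to 5,7-bis(methoxymethoxy)-6-(3-methylbut-2-en-1-yl)-4H-chromen-4-one F3. Rhodium-catalysed asymmetric conjugate addition of 4-methoxyphenylboronic acid to F3 ([Rh(OH)(cod)]2, a chiral bisphosphine or diene ligand whose antipode is chosen to deliver the aryl group to the face giving (2S), dioxane/H2O) should then give 21.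

2. Step 3. The iridium boryl catalyst may hydroborate or isomerise the prenyl alkene, or borylation of the hindered trisubstituted arene may stall. The fallback oxygenates before it prenylates; it sets out from 2 and comes back at 7. The same borylation/oxidation applied to the alkene-free 2 should give, through the arylboronate F4, 3,5-bis(methoxymethoxy)phenol F5. Silylation with i-Pr3SiCl/imidazole should give the TIPS ether F6, whose bulky, non-coordinating silyloxy group leaves the carbon between the two MOM ethers as the only site for n-BuLi, giving the aryllithium F7. CuI-catalysed allylation with 3 should give the prenylated TIPS ether F8, and Bu4NF should free the phenol 7.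

3. Step 5. Lithiation may take place in part at the benzylic and allylic CH2 of the prenyl group, or the silyl triflate may attack a MOM acetal. The fallback replaces directed metalation by halogen–lithium exchange and a silyl migration; it sets out from 7 and comes back at 14, bypassing 8 to 13. Ring bromination ortho to the hydroxyl (NBS, CH2Cl2, −78 °C; both ortho positions are equivalent and the electron-rich ring should react before the alkene) should give the bromophenol F9. O-silylation with (Me3Si)2NH should give the aryl silyl ether F10. n-BuLi at −78 °C should give the aryllithium F11, which should rearrange by 1,3 oxygen-to-carbon silyl migration (retro-Brook) to the lithium phenoxide F12, and Tf2O added to the same flask should give 14.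

**Further compounds**

F1 | step 9 | 1-[6-hydroxy-2,4-bis(methoxymethoxy)-3-(3-methylbut-2-en-1-yl)phenyl]ethan-1-one | CC(=O)c1c(O)cc(OCOC)c(CC=C(C)C)c1OCOC
F2 | step 9 | (E)-3-(dimethylamino)-1-[6-hydroxy-2,4-bis(methoxymethoxy)-3-(3-methylbut-2-en-1-yl)phenyl]prop-2-en-1-one | CN(C)/C=C/C(=O)c1c(O)cc(OCOC)c(CC=C(C)C)c1OCOC
F3 | step 9 | 5,7-bis(methoxymethoxy)-6-(3-methylbut-2-en-1-yl)-4H-chromen-4-one | O=c1ccoc2cc(OCOC)c(CC=C(C)C)c(OCOC)c12
F4 | step 3 | 2-[3,5-bis(methoxymethoxy)phenyl]-4,4,5,5-tetramethyl-1,3,2-dioxaborolane | COCOc1cc(B2OC(C)(C)C(C)(C)O2)cc(OCOC)c1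
F5 | step 3 | 3,5-bis(methoxymethoxy)phenol | COCOc1cc(O)cc(OCOC)c1
F6 | step 3 | [3,5-bis(methoxymethoxy)phenoxy]tri(propan-2-yl)silane | COCOc1cc(O[Si](C(C)C)(C(C)C)C(C)C)cc(OCOC)c1
F7 | step 3 | [2,6-bis(methoxymethoxy)-4-{[tri(propan-2-yl)silyl]oxy}phenyl]lithium | COCOc1cc(O[Si](C(C)C)(C(C)C)C(C)C)cc(OCOC)c1[Li]
F8 | step 3 | [3,5-bis(methoxymethoxy)-4-(3-methylbut-2-en-1-yl)phenoxy]tri(propan-2-yl)silane | COCOc1cc(O[Si](C(C)C)(C(C)C)C(C)C)cc(OCOC)c1CC=C(C)C
F9 | step 5 | 2-bromo-3,5-bis(methoxymethoxy)-4-(3-methylbut-2-en-1-yl)phenol | COCOc1cc(O)c(Br)c(OCOC)c1CC=C(C)C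
F10 | step 5 | [2-bromo-3,5-bis(methoxymethoxy)-4-(3-methylbut-2-en-1-yl)phenoxy]trimethylsilane | COCOc1cc(O[Si](C)(C)C)c(Br)c(OCOC)c1CC=C(C)C
F11 | step 5 | {2,4-bis(methoxymethoxy)-3-(3-methylbut-2-en-1-yl)-6-[(trimethylsilyl)oxy]phenyl}lithium | COCOc1cc(O[Si](C)(C)C)c([Li])c(OCOC)c1CC=C(C)C
F12 | step 5 | lithium 3,5-bis(methoxymethoxy)-4-(3-methylbut-2-en-1-yl)-2-(trimethylsilyl)phenoxide | [Li+].COCOc1cc([O-])c([Si](C)(C)C)c(OCOC)c1CC=C(C)C
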